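## Retrosynthetic overview

1. The last bonds are the quinone C2–N amide bond (Pd2(dba)3/Xantphos amidation of bromonaphthoquinone 29 with primary dienamide 20), then release of CO2H from its tert-butyl ester.
2. Dienamide 20 comes from a Heck union (C3–C4) of terminal alkene 14 with (Z)-3-iodo-2-methylprop-2-enamide 19.
3. The bicyclic ketal of 14 comes from methallyl 1,3-diol 11 by an oxidative ring expansion (1,2-shift of C14, oxane → oxepane) with transannular ketal closure.
4. Diol 11 comes from 2-methylpropane-1,3-diol by three [Ir(cod)Cl]2/SEGPHOS transfer-hydrogenative couplings (double crotylation, crotylation, methallylation); an iodoetherification tells the two chain ends apart.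
5. Ring order: temporary oxane (step 2) → 2,8-dioxabicyclo[3.2.1]octane (step 7) → benzenoid ring of the naphthoquinone by Diels–Alder/aromatisation (step 18).

Convention: side-chain atoms keep the target numbering in every intermediate (C1 amide carbon to C17 ketal methyl; O7, O9, O11, O13 sit on those carbons); "as in 31" means the same spatial arrangement as in the target.

Assumption: the SEGPHOS antipodes written in steps 1, 4 and 6 are those taken to give the drawn carbinol configurations; if the sense of induction is the opposite, the mirror-image ligand is used in each case.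

## Route

Step 1
Reactants: 1 2-methylpropane-1,3-diol; 2 (±)-but-3-en-2-yl acetate
Product: 3 (3S,4S,6S,7S)-3,5,7-trimethylnona-1,8-diene-4,6-diol (C4–C12 of the target; C8 not yet stereogenic)
Conditions: [Ir(cod)Cl]2 (2.5 mol%), (S)-SEGPHOS (5 mol%), 4-cyano-3-nitrobenzoic acid (10 mol%), Cs2CO3 (20 mol%), 2 (4 equiv), THF, 90 °C
Reagents that add atoms: none
Why: Transfer-hydrogenative double carbonyl crotylation (Krische type): each CH2OH is dehydrogenated in turn and the aldehyde is trapped by the (E)-σ-crotyl metal species through a closed chair, which gives anti Me/OH at both ends, while the ligand sets both carbinols with the same sense (1,3-anti diol; C6, C7, C9, C10 as in 31) and wrong-sense addition ends up in a separable pseudo-meso isomer.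

Step 2
Reactants: 3 (3S,4S,6S,7S)-3,5,7-trimethylnona-1,8-diene-4,6-diol
Product: 4 iodoether: (2,6-cis)-2-[(S)-but-3-en-2-yl]-6-(iodomethyl)-3,5-dimethyloxan-4-ol (ring O9/C9/C8/C7/C6/C5; C9 chain, Me-8, OH-7 and CH2I equatorial, Me-6 axial)
Conditions: I2 (1.1 equiv), NaHCO3 (3 equiv), MeCN, 0 °C
Reagents that add atoms: iodine, [I][I]
Why: Reversible 6-exo iodoetherification: O9 closes onto C5 through the chair with four equatorial groups, whereas closure of O7 onto C11 would force Me-8 and Me-10 1,3-diaxial, so the two vinyl groups are told apart, C4=C5 and O9–H are masked together, and C8 becomes a stereocentre with the target configuration.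

Step 3
Reactants: 4 iodoether
Product: 6 diol (4 with C11H2OH in place of the vinyl group), via aldehyde 5 (not isolated)
Conditions: O3, CH2Cl2–MeOH (4:1), –78 °C (Sudan red end point); then NaBH4, –78 → 0 °C
Reagents that add atoms: ozone, [O-][O+]=O
Why: Ozonolysis with reductive work-up cuts the only C=C left, and the aldehyde is reduced cold before C10 can epimerise.

Step 4
Reactants: 6 diol; 2 (±)-but-3-en-2-yl acetate
Product: 7 homoallylic alcohol (C10–C11H(OH)–C12H(CH3)–C13H=C14H2; O11 syn to Me-10, Me-12 anti to O11)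
Conditions: [Ir(cod)Cl]2 (2.5 mol%), (R)-SEGPHOS (5 mol%), 4-cyano-3-nitrobenzoic acid (10 mol%), Cs2CO3 (20 mol%), 2 (2 equiv), THF, 90 °C
Reagents that add atoms: none
Why: Krische-type anti-crotylation at the primary alcohol only: the closed chair with the (E)-σ-crotyl species sets Me-12 anti to O11, and the ligand, matched with Felkin–Anh addition to the α-methyl aldehyde, places O11 syn to Me-10 (C11, C12 as in 31).

Step 5
Reactants: 7 homoallylic alcohol
Product: 9 triol (7 with C13H2OH in place of the vinyl group), via aldehyde 8 (not isolated)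
Conditions: O3, CH2Cl2–MeOH (4:1), –78 °C; then NaBH4, –78 → 0 °C
Reagents that add atoms: ozone, [O-][O+]=O
Why: Ozonolysis with reductive work-up as in step 3; C12 is kept because the β-hydroxy aldehyde is reduced at low temperature.

Step 6
Reactants: 9 triol; 10 3-chloro-2-methylprop-1-ene
Product: 11 methallyl triol (C13H(OH)–C14H2–C(CH3)=CH2; O13 syn to Me-12 and anti to O11)
Conditions: [Ir(cod)Cl]2 (2.5 mol%), (S)-SEGPHOS (5 mol%), 3-nitrobenzoic acid (10 mol%), K3PO4 (1.0 equiv), 10 (3 equiv), THF, 60 °C
Reagents that add atoms: none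
Why: Transfer-hydrogenative carbonyl methallylation (Krische type) of the primary alcohol of the 1,3-diol: the ligand sets C13, and Felkin–Anh control by Me-12 and the 1,3-anti preference of the β-hydroxy aldehyde point the same way (C13 as in 31).

Step 7
Reactants: 11 methallyl triol
Product: 13 iodo ketal (4 in which C10 carries the (1S,3R,4R,5S)-1,4-dimethyl-2,8-dioxabicyclo[3.2.1]octan-3-yl group), via alkoxy iodane 12 (not isolated)
Conditions: PhI(OH)OTs (1.1 equiv), CH2Cl2–(CF3)2CHOH (4:1), –40 → 0 °C; aqueous NaHCO3 work-up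
Reagents that add atoms: none
Why: Proposed new method: oxidative ring-expanding ketalisation by trivalent iodine, in which PhI(OH)OTs adds to the CH2 end of the 1,1-disubstituted alkene, O11–H captures the tertiary cation 6-exo to give oxane 12, and loss of PhI, pushed by the ring-oxygen lone pair, drives a semipinacol-type 1,2-shift of ring carbon C14 (primary alkyl migrates in preference to methyl) to a seven-membered oxocarbenium ion that O13–H closes transannularly; the bridged ring allows only one configuration at C16 and leaves Me-12 and the C11 chain equatorial; the closest known reactions are the PhI(OH)OTs ring expansion of methylenecycloalkanes to homologous ketones and the oxidative 1,2-aryl shift of α-methylstyrenes, and the new elements are the internal hydroxyl as first nucleophile, expansion of the oxacycle formed in the flask, and ketal capture.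

Step 8
Reactants: 13 iodo ketal
Product: 14 (3S,4S,5R,6R,7R)-7-[(1S,3S,4R,5S)-1,4-dimethyl-2,8-dioxabicyclo[3.2.1]octan-3-yl]-3,5-dimethyloct-1-ene-4,6-diol
Conditions: Zn dust, EtOH, 70 °C
Reagents that add atoms: none
Why: Reductive β-elimination (Boord type): Zn inserts into C4–I and expels O9, which returns the C4=C5 vinyl group and O9–H and erases the temporary C5 stereocentre.

Step 9
Reactants: 15 prop-2-yn-1-ol
Product: 16 (Z)-3-iodo-2-methylprop-2-en-1-ol
Conditions: MeMgBr (2.5 equiv), CuI (10 mol%), THF, –10 °C → rt; then I2, –10 °C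
Reagents that add atoms: methylmagnesium bromide, C[Mg]Br; iodine, [I][I]
Why: Duboudin-type CuI-catalysed anti-carbomagnesiation of the magnesium alkoxide puts CH3 on C2 and Mg on C3 cis to CH2O in a five-membered chelate, and iodinolysis with retention gives the Z-vinyl iodide.

Step 10
Reactants: 16 (Z)-3-iodo-2-methylprop-2-en-1-ol
Product: 17 (Z)-3-iodo-2-methylprop-2-enoic acid
Conditions: TEMPO (20 mol%), PhI(OAc)2 (2.2 equiv), MeCN–H2O (1:1), rt
Reagents that add atoms: water, O
Why: Oxoammonium (TEMPO/PhI(OAc)2) oxidation of the allylic alcohol through the aldehyde hydrate to the acid under near-neutral conditions that do not isomerise the Z-alkene.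

Step 11
Reactants: 17 (Z)-3-iodo-2-methylprop-2-enoic acid
Product: 19 (Z)-3-iodo-2-methylprop-2-enamide, via acid chloride 18 (not isolated)
Conditions: (COCl)2, DMF (cat.), CH2Cl2, 0 °C; then NH3 (0.5 M in 1,4-dioxane), 0 °C
Reagents that add atoms: ammonia, N
Why: Acyl chloride formation and ammonolysis; acylation of NH3 at 0 °C is much faster than addition–elimination at the β-iodo carbon.

Step 12
Reactants: 14 terminal alkene diol; 19 (Z)-3-iodo-2-methylprop-2-enamide
Product: 20 (2Z,4E,6S,7S,8R,9R,10R)-10-[(1S,3S,4R,5S)-1,4-dimethyl-2,8-dioxabicyclo[3.2.1]octan-3-yl]-7,9-dihydroxy-2,6,8-trimethylundeca-2,4-dienamide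
Conditions: Pd(OAc)2 (10 mol%), Ag2CO3 (1.0 equiv), DMF, 45 °C, dark
Reagents that add atoms: none
Why: Heck reaction under silver-assisted (Jeffery-type) conditions: syn-carbopalladation at the terminal carbon and syn-β-hydride elimination toward conjugation give the 4E alkene, the Z-geometry of the vinyl iodide is retained, and Ag2CO3 removes iodide so that hydride re-addition and chain walking are suppressed.

Step 13
Reactants: 21 phenol
Product: 22 2,4,6-tribromophenol
Conditions: Br2 (3.1 equiv), H2O, rt
Reagents that add atoms: bromine, BrBr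
Why: Exhaustive electrophilic aromatic bromination at both ortho positions and the para position of the phenol.

Step 14
Reactants: 22 2,4,6-tribromophenol
Product: 23 2,6-dibromo-1,4-benzoquinone
Conditions: fuming HNO3, 0 °C → rt
Reagents that add atoms: nitric acid, O[N+](=O)[O-]
Why: Oxidative ipso-debromination at the para position of the phenol gives the para-quinone and leaves both bromines next to the phenol-derived carbonyl.

Step 15
Reactants: 24 methyl 3-oxobutanoate
Product: 25 methyl 2-methyl-3-oxobutanoate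
Conditions: MeI (1.05 equiv), K2CO3, acetone, 56 °C
Reagents that add atoms: iodomethane, CI
Why: C-alkylation of the β-keto ester enolate at the doubly activated carbon.

Step 16
Reactants: 25 methyl 2-methyl-3-oxobutanoate
Product: 26 5-tert-butyl 1-methyl 2-methyl-3-oxopentanedioate
Conditions: LiN(iPr)2 (2.1 equiv), THF, –78 → 0 °C; Boc2O (1.0 equiv), –78 °C; 1 M HCl
Reagents that add atoms: di-tert-butyl dicarbonate, CC(C)(C)OC(=O)OC(=O)OC(C)(C)C
Why: Huckin–Weiler dianion chemistry: the second deprotonation takes place at the terminal CH3, and this more reactive carbanion is acylated by the dicarbonate to install the tert-butyl ester regioselectively.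

Step 17
Reactants: 26 5-tert-butyl 1-methyl 2-methyl-3-oxopentanedioate
Product: 27 tert-butyl (2Z,4Z)-5-methoxy-4-methyl-3,5-bis(trimethylsilyloxy)penta-2,4-dienoate
Conditions: LiN(iPr)2 (2.2 equiv), THF, –78 °C; Me3SiCl (2.5 equiv), –78 °C → rt; non-aqueous work-up
Reagents that add atoms: chlorotrimethylsilane, C[Si](C)(C)Cl
Why: Double O-silylation of the bis-enolate (first deprotonation at the CH2 flanked by ketone and tert-butyl ester, second at CH(CH3) next to the methyl ester) gives a Chan/Brassard-type 1,3-dioxygenated diene whose alkene geometries are of no consequence.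

Step 18
Reactants: 23 2,6-dibromo-1,4-benzoquinone; 27 bis-silyl diene
Product: 29 tert-butyl 6-bromo-2,4-dihydroxy-3-methyl-5,8-dioxo-5,8-dihydronaphthalene-1-carboxylate, via cycloadduct 28 (not isolated)
Conditions: toluene, –30 °C → rt; then Et3N (1.2 equiv), 0 °C; then 1 M HCl, THF, rt
Reagents that add atoms: none
Why: Brassard-type Diels–Alder reaction and aromatisation: the nucleophilic CH(CO2tBu) terminus of the diene bonds to the unsubstituted carbon of the bromo-alkene and the ketene-acetal carbon to the C–Br carbon, so after loss of HBr, methanol and the silyl groups the peri-OH and the remaining bromine flank the same carbonyl, as the target needs.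

Step 19
Reactants: 20 primary dienamide; 29 bromonaphthoquinone
Product: 30 tert-butyl ester of 31 (tert-butyl 6-{[(2Z,4E,6S,7S,8R,9R,10R)-10-[(1S,3S,4R,5S)-1,4-dimethyl-2,8-dioxabicyclo[3.2.1]octan-3-yl]-7,9-dihydroxy-2,6,8-trimethylundeca-2,4-dienoyl]amino}-2,4-dihydroxy-3-methyl-5,8-dioxo-5,8-dihydronaphthalene-1-carboxylate)
Conditions: Pd2(dba)3 (5 mol%), Xantphos (12 mol%), Cs2CO3 (3 equiv), 1,4-dioxane, 70 °C
Reagents that add atoms: none
Why: Buchwald-type amidation of a vinylogous acyl bromide: oxidative addition of C–Br to the zerovalent palladium–Xantphos complex and C–N reductive elimination give ipso substitution only, and the secondary alcohols and the dienamide geometry are not touched.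

Step 20
Reactants: 30 tert-butyl ester
Product: 31 rifsaliniketal
Conditions: CF3CO2H–CH2Cl2 (1:4), 0 °C
Reagents that add atoms: none
Why: Acidolysis of the tert-butyl ester (loss of the tert-butyl cation as 2-methylpropene); the bicyclic ketal is the thermodynamic ketal and recloses if it ionises.

## Compound list

1 | 2-methylpropane-1,3-diol | CC(CO)CO | starting material
2 | (±)-but-3-en-2-yl acetate | CC(OC(C)=O)C=C | starting material
3 | (3S,4S,6S,7S)-3,5,7-trimethylnona-1,8-diene-4,6-diol | C=C[C@H](C)[C@H](O)C(C)[C@@H](O)[C@@H](C)C=C | intermediate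
4 | iodoether: (2,6-cis)-2-[(S)-but-3-en-2-yl]-6-(iodomethyl)-3,5-dimethyloxan-4-ol, C6–C10 as in 31 | IC[C@H]1O[C@@H]([C@@H](C)C=C)[C@H](C)[C@@H](O)[C@H]1C | intermediate
5 | aldehyde: 4 with C11H=O in place of the vinyl group | IC[C@H]1O[C@@H]([C@@H](C)C=O)[C@H](C)[C@@H](O)[C@H]1C | intermediate
6 | diol: 4 with C11H2OH in place of the vinyl group | IC[C@H]1O[C@@H]([C@@H](C)CO)[C@H](C)[C@@H](O)[C@H]1C | intermediate
7 | homoallylic alcohol: 6 extended by C11H(OH)–C12H(CH3)–CH=CH2, C11 and C12 as in 31 | IC[C@H]1O[C@@H]([C@@H](C)[C@H](O)[C@H](C)C=C)[C@H](C)[C@@H](O)[C@H]1C | intermediate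
8 | aldehyde: 7 with C13H=O in place of the vinyl group | IC[C@H]1O[C@@H]([C@@H](C)[C@H](O)[C@H](C)C=O)[C@H](C)[C@@H](O)[C@H]1C | intermediate
9 | triol: 7 with C13H2OH in place of the vinyl group | IC[C@H]1O[C@@H]([C@@H](C)[C@H](O)[C@H](C)CO)[C@H](C)[C@@H](O)[C@H]1C | intermediate
10 | 3-chloro-2-methylprop-1-ene | CC(=C)CCl | starting material
11 | methallyl triol: 9 extended by C13H(OH)–CH2–C(CH3)=CH2, C13 as in 31 | IC[C@H]1O[C@@H]([C@@H](C)[C@H](O)[C@H](C)[C@@H](O)CC(C)=C)[C@H](C)[C@@H](O)[C@H]1C | intermediate
12 | alkoxy iodane: oxane closed from O11 onto the former alkene carbon, which carries CH3 and CH2–I(Ph)OTs (either configuration at this transient carbon) | IC[C@H]1O[C@@H]([C@@H](C)[C@@H]2OC(C)(CI(c3ccccc3)OS(=O)(=O)c3ccc(C)cc3)C[C@H](O)[C@H]2C)[C@H](C)[C@@H](O)[C@H]1C | intermediate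
13 | iodo ketal: 4 in which C10 carries the (1S,3R,4R,5S)-1,4-dimethyl-2,8-dioxabicyclo[3.2.1]octan-3-yl group | IC[C@H]1O[C@@H]([C@@H](C)[C@@H]2O[C@@]3(C)CC[C@H](O3)[C@H]2C)[C@H](C)[C@@H](O)[C@H]1C | intermediate
14 | (3S,4S,5R,6R,7R)-7-[(1S,3S,4R,5S)-1,4-dimethyl-2,8-dioxabicyclo[3.2.1]octan-3-yl]-3,5-dimethyloct-1-ene-4,6-diol | C=C[C@H](C)[C@H](O)[C@@H](C)[C@@H](O)[C@@H](C)[C@@H]1O[C@@]2(C)CC[C@H](O2)[C@H]1C | intermediate
15 | prop-2-yn-1-ol | C#CCO | starting material
16 | (Z)-3-iodo-2-methylprop-2-en-1-ol | I/C=C(/C)CO | intermediate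
17 | (Z)-3-iodo-2-methylprop-2-enoic acid | I/C=C(/C)C(=O)O | intermediate
18 | (Z)-3-iodo-2-methylprop-2-enoyl chloride | I/C=C(/C)C(=O)Cl | intermediate
19 | (Z)-3-iodo-2-methylprop-2-enamide | I/C=C(/C)C(N)=O | intermediate
20 | (2Z,4E,6S,7S,8R,9R,10R)-10-[(1S,3S,4R,5S)-1,4-dimethyl-2,8-dioxabicyclo[3.2.1]octan-3-yl]-7,9-dihydroxy-2,6,8-trimethylundeca-2,4-dienamide | C/C(=C/C=C/[C@H](C)[C@H](O)[C@@H](C)[C@@H](O)[C@@H](C)[C@@H]1O[C@@]2(C)CC[C@H](O2)[C@H]1C)C(N)=O | intermediate
21 | phenol | Oc1ccccc1 | starting material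
22 | 2,4,6-tribromophenol | Oc1c(Br)cc(Br)cc1Br | intermediate
23 | 2,6-dibromo-1,4-benzoquinone | O=C1C=C(Br)C(=O)C(Br)=C1 | intermediate
24 | methyl 3-oxobutanoate | CC(=O)CC(=O)OC | starting material
25 | methyl 2-methyl-3-oxobutanoate (racemic) | CC(=O)C(C)C(=O)OC | intermediate
26 | 5-tert-butyl 1-methyl 2-methyl-3-oxopentanedioate (racemic) | COC(=O)C(C)C(=O)CC(=O)OC(C)(C)C | intermediate
27 | tert-butyl (2Z,4Z)-5-methoxy-4-methyl-3,5-bis(trimethylsilyloxy)penta-2,4-dienoate | CO/C(O[Si](C)(C)C)=C(C)/C(O[Si](C)(C)C)=C/C(=O)OC(C)(C)C | intermediate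
28 | Diels–Alder adduct of 23 and 27 (diastereomer mixture; its four sp3 stereocentres are lost in the same flask) | O=C1C(Br)=CC(=O)C2C(C(=O)OC(C)(C)C)C(O[Si](C)(C)C)=C(C)C(OC)(O[Si](C)(C)C)C12Br | intermediate
29 | tert-butyl 6-bromo-2,4-dihydroxy-3-methyl-5,8-dioxo-5,8-dihydronaphthalene-1-carboxylate | BrC1=CC(=O)c2c(C(=O)OC(C)(C)C)c(O)c(C)c(O)c2C1=O | intermediate
30 | tert-butyl ester of rifsaliniketal | C/C(=C/C=C/[C@H](C)[C@H](O)[C@@H](C)[C@@H](O)[C@@H](C)[C@@H]1O[C@@]2(C)CC[C@H](O2)[C@H]1C)C(=O)NC1=CC(=O)c2c(C(=O)OC(C)(C)C)c(O)c(C)c(O)c2C1=O | intermediate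
31 | rifsaliniketal | C/C(=C/C=C/[C@H](C)[C@H](O)[C@@H](C)[C@@H](O)[C@@H](C)[C@@H]1O[C@@]2(C)CC[C@H](O2)[C@H]1C)C(=O)NC1=CC(=O)c2c(C(=O)O)c(O)c(C)c(O)c2C1=O | target

## Step count and risks

Total step count: 20. Longest linear sequence: 11 steps (steps 1–8, 12, 19, 20).

The three steps most likely to fail are steps 7, 12 and 19.

Step 7 is the proposed oxidative ring expansion. It can fail by methyl instead of C14 migration, by oxygen participation in place of carbon migration, or by acid-catalysed hydroalkoxylation of the alkene. The fallback uses known chemistry, sets out from 7 and comes back at 13. Ozonolysis of 7 with PPh3 work-up gives β-hydroxy aldehyde 8, which is isolated in this case. But-3-enylmagnesium bromide (excess, THF, –78 °C) adds under Felkin–Anh control to give the but-3-enyl triol F1, and the C13 epimer is removed by chromatography. A Wacker-type oxidative ketalisation (PdCl2 10 mol%, CuCl, O2, DMF–H2O) then closes the 1,3-diol onto C16 and gives 13.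

Step 12 is the Heck coupling. It can fail by chain walking toward the C7 carbinol or by erosion of the Z-geometry. The fallback sets out from 14 and comes back at 20. Cross-metathesis of 14 with 4,4,5,5-tetramethyl-2-vinyl-1,3,2-dioxaborolane (second-generation Grubbs catalyst, (H2IMes)(PCy3)Cl2Ru=CHPh, CH2Cl2, 40 °C) gives the (E)-alkenylboronate F2. Suzuki–Miyaura coupling of F2 with 19 (Pd(PPh3)4, aqueous Cs2CO3, THF, rt) gives 20.

Step 19 is the C–N coupling on a bromoquinone that carries two free phenols. The fallback sets out from 29 and comes back at 30, bypassing amide 20. NaN3 (DMF, 0 °C) replaces the bromide and gives the azidoquinone F3. Staudinger reduction (PPh3, THF–H2O) gives the aminoquinone F4. N-Acylation of F4 with acid chloride 18 (pyridine, CH2Cl2, 40 °C; any phenol ester is cleaved with NaHCO3–MeOH) gives the N-quinonyl (Z)-iodoacrylamide F5. Heck coupling of F5 with alkene 14 under the conditions of step 12 gives 30.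

## Further compounds

F1 | step 7 | but-3-enyl triol: 9 extended by C13H(OH)–CH2CH2CH=CH2, C13 as in 31 | IC[C@H]1O[C@@H]([C@@H](C)[C@H](O)[C@H](C)[C@@H](O)CCC=C)[C@H](C)[C@@H](O)[C@H]1C
F2 | step 12 | (E)-alkenylboronate: 14 with a 4,4,5,5-tetramethyl-1,3,2-dioxaborolan-2-yl group on C4 | CC1(C)OB(/C=C/[C@H](C)[C@H](O)[C@@H](C)[C@@H](O)[C@@H](C)[C@@H]2O[C@@]3(C)CC[C@H](O3)[C@H]2C)OC1(C)C
F3 | step 19 | tert-butyl 6-azido-2,4-dihydroxy-3-methyl-5,8-dioxo-5,8-dihydronaphthalene-1-carboxylate | [N-]=[N+]=NC1=CC(=O)c2c(C(=O)OC(C)(C)C)c(O)c(C)c(O)c2C1=O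
F4 | step 19 | tert-butyl 6-amino-2,4-dihydroxy-3-methyl-5,8-dioxo-5,8-dihydronaphthalene-1-carboxylate | NC1=CC(=O)c2c(C(=O)OC(C)(C)C)c(O)c(C)c(O)c2C1=O
F5 | step 19 | tert-butyl 2,4-dihydroxy-6-{[(Z)-3-iodo-2-methylprop-2-enoyl]amino}-3-methyl-5,8-dioxo-5,8-dihydronaphthalene-1-carboxylate | I/C=C(/C)C(=O)NC1=CC(=O)c2c(C(=O)OC(C)(C)C)c(O)c(C)c(O)c2C1=O
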